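## Retrosynthetic overview

1. The lactone is the only ring made (both arenes are bought). It is closed last but one by dehydrogenating the 9-CH2OH of an 8-hydroxy-seco-lignan triol through the 2-hydroxy aldehyde and the lactol, the laboratory counterpart of the dehydrogenase step that closes matairesinol.
2. Triol ⇒ 2,3-epoxy-1,4-diol + arylmethyl Grignard reagent/CuI: SN2 opening at the CH carbon makes C8'–C7' and sets C8' anti to the epoxide oxygen.
3. Epoxide ⇒ (E)-2-(arylmethyl)but-2-ene-1,4-diol by titanium/tartrate epoxidation, which sets the tertiary carbinol C8 and the face for the opening.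
4. Enediol ⇒ but-2-yne-1,4-diol + the same Grignard reagent (anti carbomagnesiation, C8–C7 bond); the reagent is made once from the benzylic chloride and serves both C–C bond formations.
5. The phenols are carried as benzyl ethers and freed in the final step.

Assumption: 4-(benzyloxy)-3-methoxybenzyl chloride is taken as a catalogue compound, and the lactone is taken to arise in the plant as in matairesinol, by dehydrogenation of a 9,9'-diol through the lactol.

## Route

Step 1
Reactants: 1 4-(benzyloxy)-3-methoxybenzyl chloride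
Product: 2 [4-(benzyloxy)-3-methoxybenzyl]magnesium chloride (titrated THF stock solution, kept under argon and used as such in steps 2 and 4)
Conditions: Mg turnings (3 equiv, I2-activated), THF, 0 °C, slow addition of 1; titration
Reagents that add atoms: magnesium, [Mg]
Why: Grignard reagent formation by insertion of magnesium into the benzylic C–Cl bond, where slow addition at 0 °C onto excess metal suppresses Wurtz homocoupling and the aryl ethers are inert; no stereocentre is involved.

Step 2
Reactants: 3 but-2-yne-1,4-diol; 2 [4-(benzyloxy)-3-methoxybenzyl]magnesium chloride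
Product: 4 (E)-2-[4-(benzyloxy)-3-methoxybenzyl]but-2-ene-1,4-diol
Conditions: 3, i-PrMgCl (2.0 equiv), THF, 0 °C; then 2 (1.5 equiv), CuI (10 mol%), 0 °C → reflux; cold 1 M HCl
Reagents that add atoms: none
Why: Hydroxyl-directed anti carbomagnesiation of a propargylic alcohol (copper-assisted Grignard addition) puts the benzyl group on the alkyne carbon next to a magnesium alkoxide and magnesium on the other carbon in a five-membered chelate, so protonation gives only the alkene with the two CH2OH groups trans (E); no stereocentre is formed.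

Step 3
Reactants: 4 (E)-2-[4-(benzyloxy)-3-methoxybenzyl]but-2-ene-1,4-diol
Product: 5 [(2R,3R)-2-[4-(benzyloxy)-3-methoxybenzyl]-3-(hydroxymethyl)oxiran-2-yl]methanol
Conditions: Ti(OiPr)4 (20 mol%), D-(−)-diisopropyl tartrate (24 mol%), t-BuOOH (2 equiv, decane), 4 Å MS, CH2Cl2, −20 °C; non-aqueous citric acid work-up
Reagents that add atoms: tert-butyl hydroperoxide, CC(C)(C)OO
Why: Sharpless asymmetric epoxidation, in which the two allylic hydroxyls of the E-enediol are related by an in-plane twofold rotation so that whichever binds titanium the D-(−)-tartrate catalyst delivers oxygen to the same alkene face (the face that gives the 2R,3R series, opposite to the 2S,3S epoxides that the L-(+)-ester gives with simple (E)-allylic alcohols), which sets C8.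

Step 4
Reactants: 5 [(2R,3R)-2-[4-(benzyloxy)-3-methoxybenzyl]-3-(hydroxymethyl)oxiran-2-yl]methanol; 2 [4-(benzyloxy)-3-methoxybenzyl]magnesium chloride
Product: 6 (2S,3S)-2,3-bis[4-(benzyloxy)-3-methoxybenzyl]butane-1,2,4-triol
Conditions: 5, i-PrMgCl (2.0 equiv), THF, −40 °C; then 2 (2.0 equiv), CuI (20 mol%), THF, −40 → 0 °C; cold 1 M HCl
Reagents that add atoms: none
Why: Copper-catalysed Grignard opening of a 2,3-epoxy alcohol (SN2) takes place at the CH carbon, because the other epoxide carbon is fully substituted, and proceeds with inversion, so C8' is set anti to the C8 oxygen and the net anti addition of O and benzyl across the E-alkene gives the (2S,3S)-triol.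

Step 5
Reactants: 6 (2S,3S)-2,3-bis[4-(benzyloxy)-3-methoxybenzyl]butane-1,2,4-triol
Product: 9 (3S,4S)-3,4-bis[4-(benzyloxy)-3-methoxybenzyl]-3-hydroxyoxolan-2-one, via hydroxy aldehyde 7 (not isolated), via lactol 8 (not isolated)
Conditions: [(2,9-dimethyl-1,10-phenanthroline)Pd(OAc)]2(OTf)2 (5 mol%), 1,4-benzoquinone (2.5 equiv), MeCN–H2O 10:1, 40 °C
Reagents that add atoms: none
Why: Proposed new method: dehydrogenative lactonisation of a triol steered to the glycol terminus — the cationic divalent palladium catalyst binds the 8,9-glycol as a chelate, β-hydride elimination is possible only at the primary C9 carbinol because C8 is fully substituted, the 2-hydroxy aldehyde is captured by the 9'-hydroxyl as a five-membered lactol whose anomeric OH is again vicinal to the tertiary OH and is dehydrogenated in turn, while the isolated 9'-CH2OH binds only as a monodentate ligand and reacts more slowly; the closest known reaction types are the chelation-controlled palladium/neocuproine oxidation of vicinal diols in polyols and the oxidative lactonisation of 1,4-diols through lactols, and no stereocentre is touched because neither C8 nor C8' can enolise.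

Step 6
Reactants: 9 (3S,4S)-3,4-bis[4-(benzyloxy)-3-methoxybenzyl]-3-hydroxyoxolan-2-one
Product: 10 (3S,4S)-3-hydroxy-3,4-bis(4-hydroxy-3-methoxybenzyl)oxolan-2-one (CNP0166172.1)
Conditions: H2 (1 atm), 10% Pd/C, EtOAc–EtOH, rt
Reagents that add atoms: none
Why: Heterogeneous catalytic hydrogenolysis removes the two aryl benzyl ethers, while the lactone CH2–O bond and the tertiary alcohol are not benzylic and survive with both stereocentres untouched.

## Compound list

1 | 4-(benzyloxy)-3-methoxybenzyl chloride | ClCc1ccc(OCc2ccccc2)c(OC)c1 | starting material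
2 | [4-(benzyloxy)-3-methoxybenzyl]magnesium chloride (THF stock solution) | Cl[Mg]Cc1ccc(OCc2ccccc2)c(OC)c1 | intermediate
3 | but-2-yne-1,4-diol | OCC#CCO | starting material
4 | (E)-2-[4-(benzyloxy)-3-methoxybenzyl]but-2-ene-1,4-diol | OC/C(Cc1ccc(OCc2ccccc2)c(OC)c1)=C/CO | intermediate
5 | [(2R,3R)-2-[4-(benzyloxy)-3-methoxybenzyl]-3-(hydroxymethyl)oxiran-2-yl]methanol | OC[C@@]1(Cc2ccc(OCc3ccccc3)c(OC)c2)O[C@@H]1CO | intermediate
6 | (2S,3S)-2,3-bis[4-(benzyloxy)-3-methoxybenzyl]butane-1,2,4-triol | OC[C@](O)(Cc1ccc(OCc2ccccc2)c(OC)c1)[C@H](CO)Cc1ccc(OCc2ccccc2)c(OC)c1 | intermediate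
7 | (2S,3S)-2,3-bis[4-(benzyloxy)-3-methoxybenzyl]-2,4-dihydroxybutanal | O=C[C@](O)(Cc1ccc(OCc2ccccc2)c(OC)c1)[C@H](CO)Cc1ccc(OCc2ccccc2)c(OC)c1 | intermediate (formed in the flask, not isolated)
8 | (3S,4S)-3,4-bis[4-(benzyloxy)-3-methoxybenzyl]oxolane-2,3-diol (lactol, both anomers) | OC1OC[C@H](Cc2ccc(OCc3ccccc3)c(OC)c2)[C@@]1(O)Cc1ccc(OCc2ccccc2)c(OC)c1 | intermediate (formed in the flask, not isolated)
9 | (3S,4S)-3,4-bis[4-(benzyloxy)-3-methoxybenzyl]-3-hydroxyoxolan-2-one | O=C1OC[C@H](Cc2ccc(OCc3ccccc3)c(OC)c2)[C@@]1(O)Cc1ccc(OCc2ccccc2)c(OC)c1 | intermediate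
10 | (3S,4S)-3-hydroxy-3,4-bis(4-hydroxy-3-methoxybenzyl)oxolan-2-one (CNP0166172.1) | COc1cc(C[C@H]2COC(=O)[C@]2(O)Cc2ccc(O)c(OC)c2)ccc1O | target

## Step count and risks

Total steps: 6. Longest linear sequence: 6 (1 → 2 → 4 → 5 → 6 → 9 → 10; diol 3 enters in step 2 and the Grignard solution 2 is used again in step 4).

Three steps most likely to fail:

Step 5. The isolated 9'-CH2OH may be dehydrogenated first, which would give the regioisomeric 4-hydroxy lactone. The fallback sets out from triol 6 and returns at lactone 9. The less hindered 9'-hydroxyl is silylated selectively (TBDPSCl, imidazole, CH2Cl2, −20 °C) to give the mono-silyl ether F1. Its glycol CH2OH is oxidised in one pot (TEMPO and NaOCl catalytic, NaClO2, MeCN/NaH2PO4–Na2HPO4 buffer, 35 °C) to the silylated 2-hydroxy acid F2. TBAF in THF followed by dilute HCl frees the seco hydroxy acid F3, which closes to 9 in the acidic solution. This replaces the regioselective dehydrogenation by a protecting-group-defined oxidation and an ordinary hydroxy-acid lactonisation.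

Step 3. The free enediol and the epoxy diol product may bridge or poison the titanium–tartrate catalyst, and the tertiary epoxide carbon is acid-sensitive. The fallback sets out from enediol 4 and returns at epoxide 5. Both hydroxyls are silylated (TBSCl, imidazole, DMF) to give the bis-silyl ether F4. Shi epoxidation with the D-fructose-derived ketone (KHSO5 as the triple salt 2KHSO5·KHSO4·K2SO4, K2CO3, Bu4NHSO4 catalytic, MeCN–dimethoxymethane–aqueous Na2B4O7 buffer, 0 °C) should give the bis-silyl epoxide F5. With the single olefinic hydrogen in the position the spiro transition state requires, the ketone attacks the same face as in trans-olefins, which here is the 2R,3R epoxide. TBAF in THF then gives 5.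

Step 2. The electron-rich benzylic Grignard reagent may homocouple or add sluggishly at reflux. The fallback sets out from diol 3 and chloride 1 and returns at enediol 4. Anti hydroalumination of 3 with NaAlH2(OCH2CH2OMe)2 in THF and iodinolysis (I2, −78 °C) gives (Z)-2-iodobut-2-ene-1,4-diol F6, in which the two CH2OH groups are already trans. Zinc insertion into 1 (Zn dust, LiCl, THF) gives the benzylzinc chloride F7. Negishi coupling of F6 with F7 (Pd(OAc)2, SPhos, THF, rt) proceeds with retention of alkene geometry and gives 4.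

Further compounds
F1 | step 5 | (2S,3S)-2,3-bis[4-(benzyloxy)-3-methoxybenzyl]-4-[(tert-butyldiphenylsilyl)oxy]butane-1,2-diol | OC[C@](O)(Cc1ccc(OCc2ccccc2)c(OC)c1)[C@H](CO[Si](c1ccccc1)(c1ccccc1)C(C)(C)C)Cc1ccc(OCc2ccccc2)c(OC)c1
F2 | step 5 | (2S,3S)-2,3-bis[4-(benzyloxy)-3-methoxybenzyl]-4-[(tert-butyldiphenylsilyl)oxy]-2-hydroxybutanoic acid | OC(=O)[C@](O)(Cc1ccc(OCc2ccccc2)c(OC)c1)[C@H](CO[Si](c1ccccc1)(c1ccccc1)C(C)(C)C)Cc1ccc(OCc2ccccc2)c(OC)c1
F3 | step 5 | (2S,3S)-2,3-bis[4-(benzyloxy)-3-methoxybenzyl]-2,4-dihydroxybutanoic acid | OC(=O)[C@](O)(Cc1ccc(OCc2ccccc2)c(OC)c1)[C@H](CO)Cc1ccc(OCc2ccccc2)c(OC)c1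
F4 | step 3 | (E)-2-[4-(benzyloxy)-3-methoxybenzyl]-1,4-bis[(tert-butyldimethylsilyl)oxy]but-2-ene | CC(C)(C)[Si](C)(C)OC/C(Cc1ccc(OCc2ccccc2)c(OC)c1)=C/CO[Si](C)(C)C(C)(C)C
F5 | step 3 | (2R,3R)-2-[4-(benzyloxy)-3-methoxybenzyl]-2,3-bis[[(tert-butyldimethylsilyl)oxy]methyl]oxirane | CC(C)(C)[Si](C)(C)OC[C@@]1(Cc2ccc(OCc3ccccc3)c(OC)c2)O[C@@H]1CO[Si](C)(C)C(C)(C)C
F6 | step 2 | (Z)-2-iodobut-2-ene-1,4-diol | OC/C(I)=C/CO
F7 | step 2 | [4-(benzyloxy)-3-methoxybenzyl]zinc chloride | Cl[Zn]Cc1ccc(OCc2ccccc2)c(OC)c1
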